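**Assumption:** the target has no stereocentre and no configurationally stable axis, so it is achiral and "single enantiomer" needs no stereocontrol. The route is designed from known reaction types and has not been run.

## Retrosynthetic overview

1. Target 7 is cut by a Pechmann disconnection of the pyranone ring (lactone O1–C2 and C4–C4a) into 3,5-dimethoxycatechol 3 and ethyl 3,4-dimethoxybenzoylacetate 4.
2. Catechol 3 comes from a Dakin oxidation (CHO to OH) of commercial 2-hydroxy-4,6-dimethoxybenzaldehyde 1.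
3. Both benzene rings are bought; the only ring formed is the pyranone, in the last step.

## Route

Step 1
Reactants: 1 2-hydroxy-4,6-dimethoxybenzaldehyde
Product: 3 3,5-dimethoxybenzene-1,2-diol, via aryl formate 2 (not isolated)
Conditions: 30% aq. H2O2, H3BO3, cat. H2SO4, THF, rt, N2
Reagents that add atoms: hydrogen peroxide, OO
Why: Dakin oxidation (Baeyer–Villiger type): the hydroperoxide adduct of the aldehyde rearranges by migration of the very electron-rich aryl group (o-OH, o-OMe, p-OMe) to give formate 2, which hydrolyses in the aqueous acid, while boric acid complexes the catechol and shields it from over-oxidation; no stereocentre is formed.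

Step 2
Reactants: 3 3,5-dimethoxybenzene-1,2-diol; 4 ethyl 3-(3,4-dimethoxyphenyl)-3-oxopropanoate
Product: 7 4-(3,4-dimethoxyphenyl)-8-hydroxy-5,7-dimethoxy-2H-chromen-2-one (8-hydroxy-5,7,3',4'-tetramethoxy-4-phenylcoumarin), via aryl ketoester 5 (not isolated), via hydroxy-dihydrocoumarin 6 (not isolated)
Conditions: TFA (neat), 60 °C, N2, 16 h
Reagents that add atoms: none
Why: Pechmann condensation: transesterification, intramolecular Friedel–Crafts hydroxyalkylation at C6 of 3 (the only free carbon ortho to a hydroxyl, activated o-OH, o-OMe and p-OMe) and dehydration; the doubly flanked 2-OH cannot close a ring and becomes the 8-OH, and the product has no stereocentre.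

## Compound list

1 | 2-hydroxy-4,6-dimethoxybenzaldehyde | COc1cc(O)c(C=O)c(OC)c1 | starting material
2 | 2-hydroxy-4,6-dimethoxyphenyl formate | COc1cc(O)c(OC=O)c(OC)c1 | intermediate
3 | 3,5-dimethoxybenzene-1,2-diol | COc1cc(O)c(O)c(OC)c1 | intermediate
4 | ethyl 3-(3,4-dimethoxyphenyl)-3-oxopropanoate | CCOC(=O)CC(=O)c1ccc(OC)c(OC)c1 | starting material
5 | 2-hydroxy-3,5-dimethoxyphenyl 3-(3,4-dimethoxyphenyl)-3-oxopropanoate | COc1cc(OC)c(O)c(OC(=O)CC(=O)c2ccc(OC)c(OC)c2)c1 | intermediate
6 | 4-(3,4-dimethoxyphenyl)-4,8-dihydroxy-5,7-dimethoxychroman-2-one (racemic, transient) | COc1ccc(C2(O)CC(=O)Oc3c(O)c(OC)cc(OC)c32)cc1OC | intermediate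
7 | 4-(3,4-dimethoxyphenyl)-8-hydroxy-5,7-dimethoxy-2H-chromen-2-one | COc1ccc(-c2cc(=O)oc3c(O)c(OC)cc(OC)c23)cc1OC | target

## Totals

Total step count: 2. Longest linear sequence: 2 (1 → 3 → 7).

## Steps most likely to fail, with fallbacks

The route has only two steps, so both are listed and the third entry is a second, separate failure mode of step 2.

**1. Step 2, Pechmann ring closure (poor conversion or C–C bond formation at the wrong carbon).** The veratroyl ketone is a weak electrophile, and C4 of 3, between the two methoxy groups, is also activated. The fallback sets out from 3 and comes back at 7. Catechol 3 is acylated at its less hindered 1-OH with 3-(3,4-dimethoxyphenyl)prop-2-ynoic acid (DCC, cat. DMAP, CH2Cl2, 0 °C) to give 2-hydroxy-3,5-dimethoxyphenyl 3-(3,4-dimethoxyphenyl)prop-2-ynoate F1. A gold(I)-catalysed intramolecular 6-endo hydroarylation (Ph3PAuCl/AgOTf, DCE, rt to 60 °C) then isomerises F1 to 7. The ester tether lets only C6 reach the alkyne, so the regiochemistry no longer depends on intermolecular aromatic substitution.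

**2. Step 1, Dakin oxidation (over-oxidation of the very electron-rich catechol to quinones).** The fallback sets out from 1 and comes back at 3. Aldehyde 1 is benzylated (BnBr, K2CO3, DMF) to 2-(benzyloxy)-4,6-dimethoxybenzaldehyde F2. Baeyer–Villiger oxidation with mCPBA in CH2Cl2 gives 2-(benzyloxy)-4,6-dimethoxyphenyl formate F3, which is cleaved with aqueous NaOH in THF to 2-(benzyloxy)-4,6-dimethoxyphenol F4. Hydrogenolysis (H2, Pd/C, EtOAc) then releases 3 under reducing conditions, so the free catechol never meets an oxidant.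

**3. Step 2 again, second failure mode (decomposition of the air- and acid-sensitive catechol 3 in hot TFA).** The fallback sets out from 4 and comes back at 7, moving the 8-oxygenation to the end.
- Ketoester 4 undergoes Pechmann condensation with commercial 3,5-dimethoxyphenol in TFA. It passes in the flask through 3,5-dimethoxyphenyl 3-(3,4-dimethoxyphenyl)-3-oxopropanoate F5 and 4-(3,4-dimethoxyphenyl)-4-hydroxy-5,7-dimethoxychroman-2-one F6 and gives 4-(3,4-dimethoxyphenyl)-5,7-dimethoxy-2H-chromen-2-one F7.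
- Vilsmeier–Haack formylation (POCl3, DMF) at the most activated position, C8, gives N-{[4-(3,4-dimethoxyphenyl)-5,7-dimethoxy-2-oxo-2H-chromen-8-yl]methylidene}-N-methylmethanaminium chloride F8. Aqueous NaOAc hydrolyses it to 4-(3,4-dimethoxyphenyl)-5,7-dimethoxy-2-oxo-2H-chromene-8-carbaldehyde F9. The C8 versus C6 assignment must be confirmed by NOE (H-6 shows contacts to both OMe groups) and any C6 isomer removed.
- Baeyer–Villiger oxidation (mCPBA, CH2Cl2) gives 4-(3,4-dimethoxyphenyl)-5,7-dimethoxy-2-oxo-2H-chromen-8-yl formate F10, and mild aqueous hydrolysis (NaHCO3, THF–H2O) gives 7.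

## Further compounds

F1 | step 2 | 2-hydroxy-3,5-dimethoxyphenyl 3-(3,4-dimethoxyphenyl)prop-2-ynoate | COc1cc(OC)c(O)c(OC(=O)C#Cc2ccc(OC)c(OC)c2)c1
F2 | step 1 | 2-(benzyloxy)-4,6-dimethoxybenzaldehyde | COc1cc(OCc2ccccc2)c(C=O)c(OC)c1
F3 | step 1 | 2-(benzyloxy)-4,6-dimethoxyphenyl formate | COc1cc(OCc2ccccc2)c(OC=O)c(OC)c1
F4 | step 1 | 2-(benzyloxy)-4,6-dimethoxyphenol | COc1cc(OCc2ccccc2)c(O)c(OC)c1
F5 | step 2 | 3,5-dimethoxyphenyl 3-(3,4-dimethoxyphenyl)-3-oxopropanoate | COc1cc(OC)cc(OC(=O)CC(=O)c2ccc(OC)c(OC)c2)c1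
F6 | step 2 | 4-(3,4-dimethoxyphenyl)-4-hydroxy-5,7-dimethoxychroman-2-one (racemic, transient) | COc1ccc(C2(O)CC(=O)Oc3cc(OC)cc(OC)c32)cc1OC
F7 | step 2 | 4-(3,4-dimethoxyphenyl)-5,7-dimethoxy-2H-chromen-2-one | COc1ccc(-c2cc(=O)oc3cc(OC)cc(OC)c23)cc1OC
F8 | step 2 | N-{[4-(3,4-dimethoxyphenyl)-5,7-dimethoxy-2-oxo-2H-chromen-8-yl]methylidene}-N-methylmethanaminium chloride | COc1ccc(-c2cc(=O)oc3c(C=[N+](C)C)c(OC)cc(OC)c23)cc1OC.[Cl-]
F9 | step 2 | 4-(3,4-dimethoxyphenyl)-5,7-dimethoxy-2-oxo-2H-chromene-8-carbaldehyde | COc1ccc(-c2cc(=O)oc3c(C=O)c(OC)cc(OC)c23)cc1OC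
F10 | step 2 | 4-(3,4-dimethoxyphenyl)-5,7-dimethoxy-2-oxo-2H-chromen-8-yl formate | COc1ccc(-c2cc(=O)oc3c(OC=O)c(OC)cc(OC)c23)cc1OC
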